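Start from the feed.

common to all: free monomer 0.20 M (fed, over 8.0 h); pre-initiator 4.4 mol%
- Thursday's: transfer agent 3 mM; run made earlier
- flask: transfer agent 2.00 mM; time 8.0 h

Thursday's run (percent of the free monomer charged)

| time / h | monomer in chains / % | free monomer / % |
|---|---|---|
| 0.200 | 0.4 | 1.5 |
| 0.333 | 1.3 | 3.3 |
| 0.667 | 0 | 8.8 |
| 1.33 | 0.5 | 15.1 |
| 2.50 | 2.7 | 28.8 |

(scatter of a reading: 1 percentage point)

- the average divides the monomer in chains by the number of chains begun, living and dead together
- the earlier runs do not show the number of chains; that part of a forecast is a guess
- percentages count the whole charge, also what has not yet gone in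
- no earlier run changes the charge of transfer agent; that part of a forecast is a guess

1. average number of monomer units in a chain (chains begun, living or dead) at 8.0 h
2. part of the free monomer that has reacted at 8.0 h

First, does uptake keep pace with the feed? In Thursday's run at 2.50 h the monomer in chains stands at 2.7% and the free monomer at 28.8%, a ratio of 0.0938, so we take the free monomer of that run as close to what has gone in so far.

Then what does the free monomer present do per hour? Dividing that monomer in chains by the fed fraction summed over time, 0.391 h, gives 0.0691 h⁻¹, which we call the uptake constant, the fraction of the free monomer present that enters chains per hour, a pseudo-first-order constant; it is a reading, and its numerator carries a scatter of 1 percentage point.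

What does that give in the flask? If the constant holds through the feed and the smaller charge of transfer agent leaves it as it is, which is a guess, we reckon 23.2% reacted at 8.0 h; the earlier runs show no chains, so we offer no chain length.

The forecast says 32%, above our figure, on its ground that “a pre-initiator suggests some build-up”, and 12 units per chain, which it calls a guess.

The flask gives 16.3% reacted and 5.77 units per chain.

    free monomer + initiator → living end + monomer in chains (k = 0.0200 M⁻¹ s⁻¹)
    free monomer + living end → monomer in chains + living end, rate k2*[living end]*[free monomer] (k = 0.0250 M⁻¹ s⁻¹)
    living end + transfer agent → dead chain (kL = 0.0990 M⁻¹ s⁻¹)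
    2 living end → dead end A (k = 0.160 M⁻¹ s⁻¹)
    living end → dead end B (k = 1.80 × 10⁻⁴ s⁻¹)
    pre-initiator ⇌ initiator (K = 7.60, k = 3.60 × 10⁻⁵ s⁻¹)

In the flask the living end has a half-life of 0.97 h by transfer agent alone at charged concentrations, shorter than the 5.3 h of pre-initiator by its forward step alone, and between 4.00 h and 8.00 h the living end goes from 4.81 × 10⁻⁴ M to 3.48 × 10⁻⁴ M while pre-initiator goes from 59.7% to 35.6% of its charge. Reckoned from the gain in monomer in chains and the mean of the free monomer at the two ends, the uptake constant of this flask over that stretch is 0.0407 h⁻¹, and in the same flask read at 30 h, with 38.8% reacted, it has fallen to 0.0142 h⁻¹ over the stretch after 8.0 h.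

(The runs are simulated with constants of no real substance, and the scatter is random.)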